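**Retrosynthetic overview**
1. Isoangustone A ⇒ removal of two MOM ethers (O7, O5'). The C6–prenyl and C3'–prenyl bonds ⇒ aromatic Claisen shifts of 1,1-dimethylallyl ethers on O5 and O4', each oxygen having a single free ortho carbon.
2. The two ethers ⇒ the 5,4'-diphenol ⇒ the 5,4'-di-O-benzyl-7,5'-di-O-MOM isoflavone. The prenyl alkenes enter only after the oxidation.
3. Feature used: ring B is bonded to C3 of the pyranone ring C and carries O4' para to the C3–C1' bond, so this p-alkoxyaryl group can move as a phenonium ion from the carbon that becomes C2 to the carbon that becomes C3. Ring C (bonds C3–C1' and O1–C2) ⇒ a 2'-hydroxychalcone by iodine(III) oxidative 1,2-aryl shift and acid closure.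
4. Chalcone ⇒ Claisen–Schmidt union of a ring-A acetophenone (from 2,4,6-trihydroxyacetophenone) and a ring-B aldehyde (from 3,4-dihydroxybenzaldehyde).
5. Ring order: rings A and B are purchased; ring C is the only ring formed.

Key step: step 6

Remark on numbering: isoflavone numbering is used with the B-ring oxygens called O4' and O5' and the B-ring prenyl carbon C3' (the same compound as the 3',4'-dihydroxy-5'-prenyl description); the target is achiral.

**Step 1**
Reactants: 1 2,4,6-trihydroxyacetophenone
Product: 2 1-[2,6-dihydroxy-4-(methoxymethoxy)phenyl]ethan-1-one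
Conditions: MOMCl (1.0 equiv), i-Pr2NEt (1.2 equiv), THF, 0 °C
Reagents that add atoms: chloromethyl methyl ether, COCCl
Why: O-alkylation with an α-chloro ether; the 4-OH is para to the acetyl group and not hydrogen-bonded, so it is the most acidic and most accessible phenol and one equivalent of MOMCl should mark it preferentially (2-O- and bis-ethers are removed by chromatography).

**Step 2**
Reactants: 2 1-[2,6-dihydroxy-4-(methoxymethoxy)phenyl]ethan-1-one
Product: 3 1-[2-(benzyloxy)-6-hydroxy-4-(methoxymethoxy)phenyl]ethan-1-one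
Conditions: BnBr (1.05 equiv), K2CO3, acetone, reflux
Reagents that add atoms: benzyl bromide, BrCc1ccccc1
Why: Williamson etherification; the two phenols of 2 are equivalent, and once one is benzylated the other is held in a strong hydrogen bond to the ketone, so alkylation should stop at the mono-benzyl ether.

**Step 3**
Reactants: 4 3,4-dihydroxybenzaldehyde
Product: 5 4-(benzyloxy)-3-hydroxybenzaldehyde
Conditions: BnBr (1.0 equiv), NaHCO3, DMF, 40 °C
Reagents that add atoms: benzyl bromide, BrCc1ccccc1
Why: Regioselective Williamson etherification; the 4-OH para to the formyl group is the more acidic phenol of the catechol and the weak base ionises only that one.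

**Step 4**
Reactants: 5 4-(benzyloxy)-3-hydroxybenzaldehyde
Product: 6 4-(benzyloxy)-3-(methoxymethoxy)benzaldehyde
Conditions: MOMCl, i-Pr2NEt, CH2Cl2, 0 °C → rt
Reagents that add atoms: chloromethyl methyl ether, COCCl
Why: Standard MOM ether formation on the one remaining phenol under amine base.

**Step 5**
Reactants: 3 1-[2-(benzyloxy)-6-hydroxy-4-(methoxymethoxy)phenyl]ethan-1-one; 6 4-(benzyloxy)-3-(methoxymethoxy)benzaldehyde
Product: 7 (E)-1-[2-(benzyloxy)-6-hydroxy-4-(methoxymethoxy)phenyl]-3-[4-(benzyloxy)-3-(methoxymethoxy)phenyl]prop-2-en-1-one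
Conditions: KOH (50% aq.), EtOH, 0 °C → rt; cold dil. HCl to pH 5
Reagents that add atoms: none
Why: Claisen–Schmidt condensation; the ketone enolate adds to the non-enolisable aldehyde and E1cB dehydration gives the thermodynamically preferred (E)-enone, while benzyl and MOM ethers are inert to hydroxide.

**Step 6**
Reactants: 7 (E)-1-[2-(benzyloxy)-6-hydroxy-4-(methoxymethoxy)phenyl]-3-[4-(benzyloxy)-3-(methoxymethoxy)phenyl]prop-2-en-1-one
Product: 10 5,4'-bis(benzyloxy)-7,5'-bis(methoxymethoxy)isoflavone, via dimethyl acetal 8 (not isolated), via 2-methoxyisoflavanone 9 (not isolated)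
Conditions: PhI(OH)OTs (1.2 equiv), MeOH–HC(OMe)3 (3:1, co-solvent), rt; then the TsOH released in the flask (topped up with 0.2 equiv TsOH·H2O if needed), 40 °C, TLC control; aq. NaHCO3
Reagents that add atoms: none
Why: Iodine(III) adds to the enone C=C at the carbon next to the carbonyl while methanol adds at the benzylic carbon, and departure of iodobenzene is assisted by ring B, which bridges as a phenonium ion and ends on the former α-carbon (new C3–C1' bond), leaving an oxocarbenium ion that methanol traps as dimethyl acetal 8. This is the known hypervalent-iodine (or thallium(III)) oxidative 1,2-aryl migration of chalcones to 1,2-diaryl-3,3-dimethoxypropan-1-ones, a laboratory mimic of isoflavone synthase. The toluenesulfonic acid set free then ionises the acetal and the one free phenol closes ring C by 6-exo-trig attack of O1 on the oxocarbenium carbon C2 to give 9, which loses methanol to give the aromatic 4-pyranone. No stereocentre survives, since the one in 8 and the two in 9 are destroyed in the elimination. The step needs aryl and not aroyl migration, which the para-benzyloxy group of ring B secures by stabilising the phenonium ion, and closure through one oxygen only, which the benzyl ether on the other ortho oxygen secures. The acid stage is kept short and at or below 40 °C so that the two aryl MOM ethers, the most acid-labile groups present, should stay in place.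

**Step 7**
Reactants: 10 5,4'-bis(benzyloxy)-7,5'-bis(methoxymethoxy)isoflavone
Product: 11 5,4'-dihydroxy-7,5'-bis(methoxymethoxy)isoflavone
Conditions: H2 (1 atm), 10% Pd/C, EtOAc–MeOH, rt, stopped after uptake of 2 equiv
Reagents that add atoms: none
Why: Catalytic hydrogenolysis of the two aryl benzyl ethers; MOM ethers are inert and the vinylogous-ester C2=C3 bond of the pyranone is reduced far more slowly.

**Step 8**
Reactants: 12 2-methylbut-3-yn-2-ol
Product: 13 methyl 2-methylbut-3-yn-2-yl carbonate
Conditions: n-BuLi (1.0 equiv), THF, −78 °C; ClCO2Me, −78 °C → rt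
Reagents that add atoms: methyl chloroformate, COC(=O)Cl
Why: O-acylation of the lithium alkoxide with a chloroformate; one equivalent of base removes only the much more acidic O–H and leaves the alkyne C–H.

**Step 9**
Reactants: 11 5,4'-dihydroxy-7,5'-bis(methoxymethoxy)isoflavone; 13 methyl 2-methylbut-3-yn-2-yl carbonate
Product: 14 7,5'-bis(methoxymethoxy)-5,4'-bis[(2-methylbut-3-yn-2-yl)oxy]isoflavone
Conditions: 13 (4 equiv), DBU (4 equiv), CuCl2·2H2O (5 mol%), MeCN, 0 °C → 40 °C
Reagents that add atoms: none
Why: Copper-catalysed propargylic etherification of phenols (copper acetylide to copper allenylidene, attacked at the tertiary carbon by the phenoxide); DBU in MeCN ionises both phenols, and excess carbonate with gentle warming is planned for the hydrogen-bonded 5-OH.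

**Step 10**
Reactants: 14 7,5'-bis(methoxymethoxy)-5,4'-bis[(2-methylbut-3-yn-2-yl)oxy]isoflavone
Product: 15 7,5'-bis(methoxymethoxy)-5,4'-bis[(2-methylbut-3-en-2-yl)oxy]isoflavone
Conditions: H2 (1 atm), Lindlar catalyst, quinoline, EtOAc, rt
Reagents that add atoms: none
Why: Lindlar semi-hydrogenation of the two terminal alkynes to vinyl groups; the poisoned catalyst should leave the pyranone double bond, the MOM ethers and the tertiary allylic C–O bonds untouched.

**Step 11**
Reactants: 15 7,5'-bis(methoxymethoxy)-5,4'-bis[(2-methylbut-3-en-2-yl)oxy]isoflavone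
Product: 16 5,4'-dihydroxy-7,5'-bis(methoxymethoxy)-6,3'-bis(3-methylbut-2-en-1-yl)isoflavone
Conditions: PhNEt2, 130 °C, Ar
Reagents that add atoms: none
Why: Double aromatic Claisen rearrangement ([3,3]-sigmatropic shift, then tautomerisation); O5 has only C6 and O4' only C3' as a free ortho carbon, so each 1,1-dimethylallyl group is delivered to one site and arrives as a 3,3-dimethylallyl (prenyl) group.

**Step 12**
Reactants: 16 5,4'-dihydroxy-7,5'-bis(methoxymethoxy)-6,3'-bis(3-methylbut-2-en-1-yl)isoflavone
Product: 17 isoangustone A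
Conditions: 3 M HCl, MeOH, rt → 40 °C, Ar
Reagents that add atoms: none
Why: Acid-catalysed acetal exchange of the two aryl MOM ethers with methanol; dilute acid near room temperature is chosen so that the prenyl alkenes are not protonated and no chroman forms.

**Compound list**
1 | 2,4,6-trihydroxyacetophenone | CC(=O)c1c(O)cc(O)cc1O | starting material
2 | 1-[2,6-dihydroxy-4-(methoxymethoxy)phenyl]ethan-1-one | CC(=O)c1c(O)cc(OCOC)cc1O | intermediate
3 | 1-[2-(benzyloxy)-6-hydroxy-4-(methoxymethoxy)phenyl]ethan-1-one | CC(=O)c1c(O)cc(OCOC)cc1OCc1ccccc1 | intermediate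
4 | 3,4-dihydroxybenzaldehyde | O=Cc1ccc(O)c(O)c1 | starting material
5 | 4-(benzyloxy)-3-hydroxybenzaldehyde | O=Cc1ccc(OCc2ccccc2)c(O)c1 | intermediate
6 | 4-(benzyloxy)-3-(methoxymethoxy)benzaldehyde | O=Cc1ccc(OCc2ccccc2)c(OCOC)c1 | intermediate
7 | (E)-1-[2-(benzyloxy)-6-hydroxy-4-(methoxymethoxy)phenyl]-3-[4-(benzyloxy)-3-(methoxymethoxy)phenyl]prop-2-en-1-one | O=C(/C=C/c1ccc(OCc2ccccc2)c(OCOC)c1)c1c(O)cc(OCOC)cc1OCc1ccccc1 | intermediate
8 | 1-[2-(benzyloxy)-6-hydroxy-4-(methoxymethoxy)phenyl]-2-[4-(benzyloxy)-3-(methoxymethoxy)phenyl]-3,3-dimethoxypropan-1-one (racemic) | COC(OC)C(c1ccc(OCc2ccccc2)c(OCOC)c1)C(=O)c1c(O)cc(OCOC)cc1OCc1ccccc1 | intermediate (not isolated)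
9 | 5-(benzyloxy)-3-[4-(benzyloxy)-3-(methoxymethoxy)phenyl]-2-methoxy-7-(methoxymethoxy)chroman-4-one (racemic, mixture of diastereomers) | COC1Oc2cc(OCOC)cc(OCc3ccccc3)c2C(=O)C1c1ccc(OCc2ccccc2)c(OCOC)c1 | intermediate (not isolated)
10 | 5,4'-bis(benzyloxy)-7,5'-bis(methoxymethoxy)isoflavone [5-(benzyloxy)-3-[4-(benzyloxy)-3-(methoxymethoxy)phenyl]-7-(methoxymethoxy)-4H-chromen-4-one] | O=c1c(-c2ccc(OCc3ccccc3)c(OCOC)c2)coc2cc(OCOC)cc(OCc3ccccc3)c12 | intermediate
11 | 5,4'-dihydroxy-7,5'-bis(methoxymethoxy)isoflavone [5-hydroxy-3-[4-hydroxy-3-(methoxymethoxy)phenyl]-7-(methoxymethoxy)-4H-chromen-4-one] | O=c1c(-c2ccc(O)c(OCOC)c2)coc2cc(OCOC)cc(O)c12 | intermediate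
12 | 2-methylbut-3-yn-2-ol | CC(C)(O)C#C | starting material
13 | methyl 2-methylbut-3-yn-2-yl carbonate | COC(=O)OC(C)(C)C#C | intermediate
14 | 7,5'-bis(methoxymethoxy)-5,4'-bis[(2-methylbut-3-yn-2-yl)oxy]isoflavone | O=c1c(-c2ccc(OC(C)(C)C#C)c(OCOC)c2)coc2cc(OCOC)cc(OC(C)(C)C#C)c12 | intermediate
15 | 7,5'-bis(methoxymethoxy)-5,4'-bis[(2-methylbut-3-en-2-yl)oxy]isoflavone | O=c1c(-c2ccc(OC(C)(C)C=C)c(OCOC)c2)coc2cc(OCOC)cc(OC(C)(C)C=C)c12 | intermediate
16 | 5,4'-dihydroxy-7,5'-bis(methoxymethoxy)-6,3'-bis(3-methylbut-2-en-1-yl)isoflavone | CC(C)=CCc1cc(-c2coc3cc(OCOC)c(CC=C(C)C)c(O)c3c2=O)cc(OCOC)c1O | intermediate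
17 | isoangustone A [3-[3,4-dihydroxy-5-(3-methylbut-2-en-1-yl)phenyl]-5,7-dihydroxy-6-(3-methylbut-2-en-1-yl)-4H-chromen-4-one] | CC(C)=CCc1cc(-c2coc3cc(O)c(CC=C(C)C)c(O)c3c2=O)cc(O)c1O | target

**Step count and risks**
Total steps: 12. Longest linear sequence: 9 steps (1 → 2 → 3 → 7 → 10 → 11 → 14 → 15 → 16 → 17; the branch from 4 is equally long).

Steps most likely to fail:

Step 6. The aryl MOM ethers may be solvolysed by the sulfonic acid in methanol in competition with ring closure, or closure may be too slow under acid mild enough to spare them. Fallback: setting out from 7, the same iodine(III) oxidation is followed by methanolic HCl at 55 °C, which is allowed both to close ring C and to strip the two MOM groups, giving 5,4'-bis(benzyloxy)-7,5'-dihydroxyisoflavone F1. Neither free phenol of F1 is hydrogen-bonded to the carbonyl, so MOMCl and i-Pr2NEt in CH2Cl2 should put both ethers back, and the route is rejoined at 10.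

Step 9. Etherification may stop at O4' because the 5-OH is tied up in a hydrogen bond to the C4 carbonyl and reacts sluggishly with the tertiary electrophile. Fallback: setting out from 11, allyl bromide and K2CO3 in DMF at 60 °C (a primary halide, which does alkylate such phenols) should give 5,4'-bis(allyloxy)-7,5'-bis(methoxymethoxy)isoflavone F2. Claisen rearrangement in PhNEt2 at 190 °C then moves both allyl groups to their only free ortho carbons, giving 6,3'-diallyl-5,4'-dihydroxy-7,5'-bis(methoxymethoxy)isoflavone F3. Olefin cross-metathesis of F3 with 2-methylbut-2-ene (Grubbs second-generation catalyst, CH2Cl2, 40 °C) converts both allyl groups into prenyl groups, and the route is rejoined at 16.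

Step 12. Brønsted acid may protonate the prenyl alkenes, and the neighbouring phenols would then capture the tertiary cations to form dimethylchroman rings. Fallback: setting out from 16, TMSOTf with 2,2'-bipyridyl in CH2Cl2 at 0 °C exchanges each aryl MOM ether for an aryl silyl ether without free protic acid and silylates the two free phenols as well, giving 5,7,4',5'-tetrakis(trimethylsilyloxy)-6,3'-bis(3-methylbut-2-en-1-yl)isoflavone F4. Hydrolysis of F4 in aqueous THF at pH 7 should then give 17.

**Further compounds**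
F1 | step 6 | 5,4'-bis(benzyloxy)-7,5'-dihydroxyisoflavone | O=c1c(-c2ccc(OCc3ccccc3)c(O)c2)coc2cc(O)cc(OCc3ccccc3)c12
F2 | step 9 | 5,4'-bis(allyloxy)-7,5'-bis(methoxymethoxy)isoflavone | O=c1c(-c2ccc(OCC=C)c(OCOC)c2)coc2cc(OCOC)cc(OCC=C)c12
F3 | step 9 | 6,3'-diallyl-5,4'-dihydroxy-7,5'-bis(methoxymethoxy)isoflavone | C=CCc1cc(-c2coc3cc(OCOC)c(CC=C)c(O)c3c2=O)cc(OCOC)c1O
F4 | step 12 | 5,7,4',5'-tetrakis(trimethylsilyloxy)-6,3'-bis(3-methylbut-2-en-1-yl)isoflavone | CC(C)=CCc1cc(-c2coc3cc(O[Si](C)(C)C)c(CC=C(C)C)c(O[Si](C)(C)C)c3c2=O)cc(O[Si](C)(C)C)c1O[Si](C)(C)C
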